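**Retrosynthetic overview**
1. The strategy rests on the run C10 oxirane (bearing C14H2OH) – C1 – cis C2=C3 – C4 oxirane (bearing C15) – C5. This is a doubly epoxidised cyclodeca-1(10),2,4-triene, the ring-opened form of a cis-fused hexalin (ring A = C1–C5, C10; ring B = C5–C10) whose shared C5–C10 bond is cut. C5–C10, C14 and the oxygens on C6, C7 and C8 reproduce shikimic acid.
2. Disconnections, backwards: C8 ester; C4–C5 oxirane (oxygen delivered from the C8 hydroxyl); C1–C10 oxirane (tartrate-controlled, from the C14 allylic alcohol); photochemical six-electron opening of a hexalin butenolide.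
3. The butenolide comes from an intramolecular Horner–Wadsworth–Emmons reaction of a C6 phosphonoacyl ester onto a C7 ketone; ring A from a Diels–Alder reaction of a 5-epi-shikimate with a 1-methoxy-3-silyloxybutadiene.
4. Ring order: ring B (bought), ring A (cycloaddition), butenolide (olefination), ten-membered ring (cleavage of the A/B fusion bond), then the C1–C10 and the C4–C5 oxirane.

Key step: step 20

Remark on the chemistry: germacrane atom numbers are used from compound 8 on (shikimate C1, C2, C3, C4, C5, C6 and the carboxyl carbon become C10, C5, C6, C7, C8, C9 and C14). It is assumed that the ring-trans C1=C10 alkene of the ten-membered triene can rotate through the ring at about −30 °C, as in related cyclodeca-1(10),4-dienes, so that the tartrate reagent can choose its face.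

**Step 1**
Reactants: 1 (−)-shikimic acid
Product: 2 methyl shikimate
Conditions: MeOH, camphorsulfonic acid (cat.), reflux
Reagents that add atoms: methanol, CO
Why: Fischer esterification of the conjugated acid leaves the three carbinol centres untouched.

**Step 2**
Reactants: 2 methyl shikimate
Product: 3 methyl 3,4-O-isopropylideneshikimate
Conditions: Me2C(OMe)2, camphorsulfonic acid (cat.), acetone, rt
Reagents that add atoms: 2,2-dimethoxypropane, COC(C)(C)OC
Why: Acid-catalysed transketalisation selects the cis-3,4-diol, the only pair that can form an unstrained dioxolane, and leaves the trans C5 hydroxyl free.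

**Step 3**
Reactants: 3 methyl 3,4-O-isopropylideneshikimate
Product: 4 methyl 5-epi-3,4-O-isopropylidene-5-O-(4-nitrobenzoyl)shikimate
Conditions: 4-nitrobenzoic acid, PPh3, iPrO2CN=NCO2iPr, THF, 0 °C to rt
Reagents that add atoms: 4-nitrobenzoic acid, OC(=O)c1ccc(cc1)[N+](=O)[O-]
Why: The Mitsunobu reaction displaces the activated C5 oxygen with SN2 inversion, which places the new C5–O bond (the later C8 centre) cis to the acetonide oxygens.

**Step 4**
Reactants: 4 the 4-nitrobenzoate
Product: 5 methyl 5-epi-3,4-O-isopropylideneshikimate
Conditions: K2CO3 (cat.), MeOH, 0 °C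
Reagents that add atoms: none
Why: Base-catalysed transesterification removes the electron-poor aryl ester, while the conjugated methyl ester can only exchange with the solvent to give itself.

**Step 5**
Reactants: 5 methyl 5-epi-3,4-O-isopropylideneshikimate
Product: 6 methyl 5-epi-3,4-O-isopropylidene-5-O-(tert-butyldimethylsilyl)shikimate (all three oxygens on one ring face)
Conditions: tBuMe2SiOTf, 2,6-lutidine, CH2Cl2, 0 °C
Reagents that add atoms: tert-butyldimethylsilyl triflate, CC(C)(C)[Si](C)(C)OS(=O)(=O)C(F)(F)F
Why: The silyl triflate silylates the hindered secondary alcohol and completes a dienophile whose three oxygens screen one face.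

**Step 6**
Reactants: 6 the silylated 5-epi-shikimate; 7 (E)-1-methoxy-3-(trimethylsilyloxy)buta-1,3-diene
Product: 9 cis-fused bicyclic 1-en-3-one bearing the angular methyl ester at C10 (H5 and the ester on the face of O6, O7 and O8), via silyl enol ether cycloadduct 8 (not isolated)
Conditions: 7 (4 equiv), toluene, sealed tube, 160 °C; then 0.05 M HCl, THF/H2O, 0 °C
Reagents that add atoms: none
Why: The Diels–Alder reaction joins the nucleophilic CH2 terminus of the diene to the ester β-carbon (C5) and the methoxy carbon to C10, suprafacially (cis fusion) and on the face away from the acetonide and silyloxy groups, which sets C5 and C10; dilute acid then cleaves the silyl enol ether and eliminates methanol to the enone.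

**Step 7**
Reactants: 9 the bicyclic enone
Product: 10 4-methyl enone (both C4 epimers)
Conditions: LiN(iPr)2, THF, −78 °C; MeI, −78 to −30 °C
Reagents that add atoms: iodomethane, CI
Why: Kinetic deprotonation can only occur at the α′-carbon C4 (C10 is quaternary), and alkylation of this cross-conjugated enolate brings in C15; the C4 configuration is irrelevant because C4 becomes trigonal in step 8.

**Step 8**
Reactants: 10 the 4-methyl enone
Product: 11 dienyl triflate (C1=C2 and C3(OTf)=C4)
Conditions: KN(SiMe3)2, THF, −78 °C; PhNTf2, −78 to 0 °C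
Reagents that add atoms: N-phenylbis(trifluoromethanesulfonimide), O=S(=O)(N(c1ccccc1)S(=O)(=O)C(F)(F)F)C(F)(F)F
Why: The single remaining α-proton (H4) is removed and O-sulfonylation of the dienolate fixes both double bonds of the ring A diene.

**Step 9**
Reactants: 11 the dienyl triflate
Product: 12 cis-hexalin 1,3-diene methyl ester
Conditions: Pd(OAc)2 (5 mol%), PPh3, HCO2H, Bu3N, DMF, 60 °C
Reagents that add atoms: none
Why: Zerovalent palladium formed in the flask inserts into the vinyl C–O triflate bond and formate supplies hydride (reductive cleavage of an enol triflate); the quaternary C10 rules out aromatisation.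

**Step 10**
Reactants: 12 the diene ester
Product: 13 C14 primary alcohol
Conditions: iBu2AlH (2.5 equiv), CH2Cl2, −78 to 0 °C; aqueous potassium sodium tartrate
Reagents that add atoms: none
Why: Hydride reduction converts the angular ester into the C14 carbinol while the unactivated diene, the acetal and the silyl ether are inert.

**Step 11**
Reactants: 13 the C14 alcohol
Product: 14 C14 triisopropylsilyl ether
Conditions: iPr3SiOTf, 2,6-lutidine, CH2Cl2, 0 °C
Reagents that add atoms: triisopropylsilyl triflate, CC(C)[Si](C(C)C)(C(C)C)OS(=O)(=O)C(F)(F)F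
Why: Silylation with the reactive triflate masks the neopentyl alcohol as an ether bulky enough to outlast the acid of step 12.

**Step 12**
Reactants: 14 the fully protected hexalin
Product: 15 6,7-diol (C14 triisopropylsilyl and C8 tert-butyldimethylsilyl ethers kept)
Conditions: AcOH/H2O (4:1), 40 °C
Reagents that add atoms: none
Why: Acid hydrolysis of the dioxolane should be much faster than cleavage of the hindered secondary and neopentyl silyl ethers.

**Step 13**
Reactants: 16 allyl 2-(diethoxyphosphoryl)acetate; 17 (triisopropylsilyloxy)methyl chloride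
Product: 18 allyl 2-(diethoxyphosphoryl)-3-(triisopropylsilyloxy)propanoate (racemic)
Conditions: NaH, THF, 0 °C; then 17, 0 °C to rt (16 in slight excess)
Reagents that add atoms: none
Why: The stabilised phosphonoacetate carbanion is C-alkylated by the reactive α-chloro ether, which brings in C13 and its oxygen; the new centre is racemic and later becomes trigonal C11.

**Step 14**
Reactants: 18 the allyl ester
Product: 19 2-(diethoxyphosphoryl)-3-(triisopropylsilyloxy)propanoic acid (racemic)
Conditions: Pd(PPh3)4 (3 mol%), morpholine, THF, rt; cold dilute acid wash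
Reagents that add atoms: none
Why: Zerovalent palladium ionises the allyl ester to a π-allyl complex that morpholine captures, freeing the acid under neutral conditions that spare the silyl ether and avoid β-elimination of the silyloxy group.

**Step 15**
Reactants: 15 the 6,7-diol; 19 the phosphono acid
Product: 22 C6 phosphonoacyl ester with free C7 hydroxyl, via stannylene acetal 20 (not isolated), via acid chloride 21 (not isolated)
Conditions: 15, Bu2SnO, toluene, reflux with removal of water; separately 19, 1-chloro-N,N,2-trimethylprop-1-enylamine, CH2Cl2, 0 °C; then combined, 0 °C to rt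
Reagents that add atoms: none
Why: A dibutylstannylene acetal of a cis-1,2-diol is acylated at its equatorial oxygen, here O6, because ring B prefers the chair with O6, O8 and C14 equatorial and O7 axial, so the C7 hydroxyl stays free.

**Step 16**
Reactants: 22 the C6 ester
Product: 23 C7 ketone
Conditions: Dess–Martin periodinane, CH2Cl2, 0 °C to rt
Reagents that add atoms: none
Why: Dess–Martin oxidation converts the hindered axial alcohol into the ketone under near-neutral conditions that do not epimerise C6 or C8.

**Step 17**
Reactants: 23 the keto phosphonate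
Product: 24 silylated tricyclic hexalin butenolide
Conditions: LiCl, iPr2NEt, MeCN, rt
Reagents that add atoms: none
Why: In this intramolecular Horner–Wadsworth–Emmons reaction the lithium-chelated phosphonate carbanion adds to the C7 ketone and loses diethyl phosphate, which forms C7=C11, closes the five-membered lactone and erases the racemic phosphonate centre.

**Step 18**
Reactants: 24 the silylated butenolide
Product: 25 hexalin butenolide triol (free C8, C13 and C14 hydroxyls)
Conditions: HF·pyridine, pyridine, THF, 0 °C to rt
Reagents that add atoms: none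
Why: Fluoride cleaves all three silyl ethers, and the pyridine buffer protects the diene and the butenolide.

**Step 19**
Reactants: 25 the triol
Product: 26 hexalin butenolide C13 acetate with free C8 and C14 hydroxyls
Conditions: Ac2O (1.0 equiv), 2,4,6-collidine, CH2Cl2, −40 °C
Reagents that add atoms: acetic anhydride, CC(=O)OC(C)=O
Why: Kinetic acylation with one equivalent should pick the unhindered allylic primary C13 hydroxyl over the neopentyl C14 and the secondary C8 hydroxyl.

**Step 20**
Reactants: 26 the hexalin butenolide acetate
Product: 27 cyclodeca-1(10),2,4-trienolide (C9 trans to C2 across C1=C10, cis C2=C3, C3 cis to C6 across C4=C5)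
Conditions: hν (300 nm lamps, Pyrex), degassed CH2Cl2 (about 2 mM), −78 °C, to partial conversion; solution kept cold and transferred at once (unchanged 26 is recovered after step 21 and recycled)
Reagents that add atoms: none
Why: Excitation of the ring A diene (C1=C2–C3=C4) triggers a conrotatory six-electron electrocyclic opening in which the C5–C10 sigma bond breaks while C1=C10 and C4=C5 form and the middle double bond remains as cis C2=C3. The closest known reaction type is the photochemical opening of ring-fused cyclohexa-1,3-dienes to cyclodeca-1,3,5-trienes, as with eudesma-1,3-dien-6,12-olides and with provitamin D. The ten-membered carbocycle is not closed end to end; it appears when rings A and B lose their common bond, so no macrocyclisation is involved. No stereocentre is created (C5 and C10 are erased); what is set is alkene geometry, and a cis fusion combined with conrotation must give one ring-trans and one ring-cis terminal alkene. The step needs torquoselectivity (C9 outward, C6 inward), which should follow from the ground-state helicity of the diene: the planar butenolide forces O6 equatorial and so locks ring B in the chair with O6, O8 and C14 equatorial, which makes C9 and H5 pseudoequatorial on ring A (they turn outward) and C14 and C6 pseudoaxial (they turn inward) by least motion. Chemoselectivity rests on the diene absorbing at longer wavelength than the butenolide and on the quaternary C10 blocking aromatisation, while low temperature and partial conversion limit secondary photolysis, hydrogen shift and thermal disrotatory reclosure.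

**Step 21**
Reactants: 27 the trienolide (cold photolysate)
Product: 28 C1–C10 trans-oxirane (C1 R, C10 S), a dienyl epoxide
Conditions: Ti(OiPr)4 (1.2 equiv), L-(+)-diethyl tartrate (1.5 equiv), tBuOOH (2 equiv, in decane), 4 Å sieves, CH2Cl2, −30 °C
Reagents that add atoms: tert-butyl hydroperoxide, CC(C)(C)OO
Why: In the Sharpless asymmetric epoxidation the titanium tartrate binds the C14 alkoxide and passes the peroxide oxygen only to the adjacent C1=C10 bond, on the face set by L-(+)-tartrate (C10 S, C1 R), which should be the outer face of the conformer that holds C14 on the ring face opposite O6; the trans relation of C9 and C2 is copied from the alkene, and the oxidation removes the hexatriene that could reclose.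

**Step 22**
Reactants: 28 the dienyl epoxide
Product: 29 bis-oxirane with free C8 and C14 hydroxyls
Conditions: VO(acac)2 (5 mol%), tBuOOH (1.1 equiv, in decane), CH2Cl2, 0 °C
Reagents that add atoms: tert-butyl hydroperoxide, CC(C)(C)OO
Why: In this vanadium-catalysed hydroxyl-directed epoxidation the vanadate ester of the bishomoallylic C8 hydroxyl should deliver oxygen to the electron-rich trisubstituted C4=C5 bond on the face syn to C7, which is the concave face once H6 eclipses the alkene to avoid allylic strain with C3; the cis relation of C3 and C6 comes from the alkene.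

**Step 23**
Reactants: 29 the bis-oxirane diol; 30 (R)-2-methylbutanoic acid
Product: 33 target CNP0108300.1, via C14 triethylsilyl ether 31 (not isolated), via silylated C8 ester 32 (not isolated)
Conditions: Et3SiCl (1.05 equiv), imidazole, CH2Cl2, −40 °C; then 30, iPrN=C=NiPr, DMAP (cat.), 0 °C; then Et3N·3HF, 0 °C
Reagents that add atoms: none
Why: The primary C14 hydroxyl is silylated first on steric grounds, carbodiimide and DMAP esterification (Steglich type) then acylates the only free hydroxyl at C8 with retention, and buffered fluoride frees C14 without opening the vinyl oxiranes; the side-chain centre is bought in 30.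

**Compound list**
1 | (−)-shikimic acid | OC(=O)C1=C[C@@H](O)[C@@H](O)[C@H](O)C1 | starting material
2 | methyl shikimate | COC(=O)C1=C[C@@H](O)[C@@H](O)[C@H](O)C1 | intermediate
3 | methyl 3,4-O-isopropylideneshikimate | COC(=O)C1=C[C@H]2OC(C)(C)O[C@H]2[C@H](O)C1 | intermediate
4 | methyl 5-epi-3,4-O-isopropylidene-5-O-(4-nitrobenzoyl)shikimate | COC(=O)C1=C[C@H]2OC(C)(C)O[C@H]2[C@@H](OC(=O)c3ccc(cc3)[N+](=O)[O-])C1 | intermediate
5 | methyl 5-epi-3,4-O-isopropylideneshikimate | COC(=O)C1=C[C@H]2OC(C)(C)O[C@H]2[C@@H](O)C1 | intermediate
6 | methyl 5-epi-3,4-O-isopropylidene-5-O-(tert-butyldimethylsilyl)shikimate | COC(=O)C1=C[C@H]2OC(C)(C)O[C@H]2[C@@H](O[Si](C)(C)C(C)(C)C)C1 | intermediate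
7 | (E)-1-methoxy-3-(trimethylsilyloxy)buta-1,3-diene | CO/C=C/C(=C)O[Si](C)(C)C | starting material
8 | silyl enol ether cycloadduct (C1 methoxy epimers, C2=C3 enol silyl ether) | COC(=O)[C@@]12C(OC)C=C(O[Si](C)(C)C)C[C@@H]1[C@H]3OC(C)(C)O[C@H]3[C@@H](O[Si](C)(C)C(C)(C)C)C2 | intermediate
9 | cis-fused 1-en-3-one with angular methyl ester | COC(=O)[C@@]12C=CC(=O)C[C@@H]1[C@H]3OC(C)(C)O[C@H]3[C@@H](O[Si](C)(C)C(C)(C)C)C2 | intermediate
10 | 4-methyl enone (C4 epimers) | COC(=O)[C@@]12C=CC(=O)C(C)[C@@H]1[C@H]3OC(C)(C)O[C@H]3[C@@H](O[Si](C)(C)C(C)(C)C)C2 | intermediate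
11 | dienyl triflate | COC(=O)[C@@]12C=CC(OS(=O)(=O)C(F)(F)F)=C(C)[C@@H]1[C@H]3OC(C)(C)O[C@H]3[C@@H](O[Si](C)(C)C(C)(C)C)C2 | intermediate
12 | cis-hexalin 1,3-diene methyl ester | COC(=O)[C@@]12C=CC=C(C)[C@@H]1[C@H]3OC(C)(C)O[C@H]3[C@@H](O[Si](C)(C)C(C)(C)C)C2 | intermediate
13 | cis-hexalin diene C14 alcohol | OC[C@@]12C=CC=C(C)[C@@H]1[C@H]3OC(C)(C)O[C@H]3[C@@H](O[Si](C)(C)C(C)(C)C)C2 | intermediate
14 | C14 triisopropylsilyl ether | CC(C)[Si](C(C)C)(C(C)C)OC[C@@]12C=CC=C(C)[C@@H]1[C@H]3OC(C)(C)O[C@H]3[C@@H](O[Si](C)(C)C(C)(C)C)C2 | intermediate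
15 | cis-hexalin diene 6,7-diol | CC(C)[Si](C(C)C)(C(C)C)OC[C@@]12C=CC=C(C)[C@@H]1[C@@H](O)[C@@H](O)[C@@H](O[Si](C)(C)C(C)(C)C)C2 | intermediate
16 | allyl 2-(diethoxyphosphoryl)acetate | CCOP(=O)(OCC)CC(=O)OCC=C | starting material
17 | (triisopropylsilyloxy)methyl chloride | ClCO[Si](C(C)C)(C(C)C)C(C)C | starting material
18 | allyl 2-(diethoxyphosphoryl)-3-(triisopropylsilyloxy)propanoate (racemic) | CCOP(=O)(OCC)C(CO[Si](C(C)C)(C(C)C)C(C)C)C(=O)OCC=C | intermediate
19 | 2-(diethoxyphosphoryl)-3-(triisopropylsilyloxy)propanoic acid (racemic) | CCOP(=O)(OCC)C(CO[Si](C(C)C)(C(C)C)C(C)C)C(=O)O | intermediate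
20 | 6,7-O-dibutylstannylene acetal of 15 | CC(C)[Si](C(C)C)(C(C)C)OC[C@@]12C=CC=C(C)[C@@H]1[C@H]3O[Sn](CCCC)(CCCC)O[C@H]3[C@@H](O[Si](C)(C)C(C)(C)C)C2 | intermediate
21 | 2-(diethoxyphosphoryl)-3-(triisopropylsilyloxy)propanoyl chloride | CCOP(=O)(OCC)C(CO[Si](C(C)C)(C(C)C)C(C)C)C(Cl)=O | intermediate
22 | C6 phosphonoacyl ester with free C7 hydroxyl | CC(C)[Si](C(C)C)(C(C)C)OC[C@@]12C=CC=C(C)[C@@H]1[C@@H](OC(=O)C(CO[Si](C(C)C)(C(C)C)C(C)C)P(=O)(OCC)OCC)[C@@H](O)[C@@H](O[Si](C)(C)C(C)(C)C)C2 | intermediate
23 | C7 ketone | CC(C)[Si](C(C)C)(C(C)C)OC[C@@]12C=CC=C(C)[C@@H]1[C@@H](OC(=O)C(CO[Si](C(C)C)(C(C)C)C(C)C)P(=O)(OCC)OCC)C(=O)[C@@H](O[Si](C)(C)C(C)(C)C)C2 | intermediate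
24 | silylated tricyclic hexalin butenolide | CC(C)[Si](C(C)C)(C(C)C)OC[C@@]12C=CC=C(C)[C@@H]1[C@H]3OC(=O)C(CO[Si](C(C)C)(C(C)C)C(C)C)=C3[C@@H](O[Si](C)(C)C(C)(C)C)C2 | intermediate
25 | hexalin butenolide triol | OC[C@@]12C=CC=C(C)[C@@H]1[C@H]3OC(=O)C(CO)=C3[C@@H](O)C2 | intermediate
26 | hexalin butenolide C13 acetate (8,14-diol) | OC[C@@]12C=CC=C(C)[C@@H]1[C@H]3OC(=O)C(COC(C)=O)=C3[C@@H](O)C2 | intermediate
27 | cyclodeca-1(10),2,4-trienolide | O[C@H]1C/C(CO)=C/C=C\C(C)=C/[C@H]2OC(=O)C(COC(C)=O)=C12 | intermediate
28 | C1–C10 trans-oxirane, dienyl epoxide | O[C@H]1C[C@@]2(CO)O[C@@H]2/C=C\C(C)=C/[C@H]2OC(=O)C(COC(C)=O)=C12 | intermediate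
29 | bis-oxirane 8,14-diol | O[C@H]1C[C@@]2(CO)O[C@@H]2/C=C\[C@@]2(C)O[C@H]2[C@H]2OC(=O)C(COC(C)=O)=C12 | intermediate
30 | (R)-2-methylbutanoic acid | CC[C@@H](C)C(=O)O | starting material
31 | C14 triethylsilyl ether of 29 | O[C@H]1C[C@@]2(CO[Si](CC)(CC)CC)O[C@@H]2/C=C\[C@@]2(C)O[C@H]2[C@H]2OC(=O)C(COC(C)=O)=C12 | intermediate
32 | C14 triethylsilyl ether, C8 (R)-2-methylbutanoate | CC[C@@H](C)C(=O)O[C@H]1C[C@@]2(CO[Si](CC)(CC)CC)O[C@@H]2/C=C\[C@@]2(C)O[C@H]2[C@H]2OC(=O)C(COC(C)=O)=C12 | intermediate
33 | CNP0108300.1 | CC[C@@H](C)C(=O)O[C@H]1C[C@@]2(CO)O[C@@H]2/C=C\[C@@]2(C)O[C@H]2[C@H]2OC(=O)C(COC(C)=O)=C12 | target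

**Step count**
Total: 23 steps. Longest linear sequence: 21 steps (steps 1–12 and 15–23, from compound 1).

**Steps most likely to fail**

Step 20. The nascent ring-trans alkene may be intercepted by the free hydroxyl groups, and the triene may be lost to secondary photoisomerisation, hydrogen shift or thermal disrotatory reclosure before it reaches the oxidant. The fallback changes the substrate of the ring opening and sets out from 26. Both hydroxyls are silylated (Et3SiCl, imidazole) to the C8,C14-bis(triethylsilyl) ether F1. F1 is irradiated in pentane/ether at about −90 °C, where a hydroxyl-free, non-polar substrate stays in solution, to give the bis-silylated trienolide F2. Cold HF·pyridine/pyridine (−40 °C) frees only the primary C14 hydroxyl to give the C8 mono(triethylsilyl) trienolide F3. F3 is epoxidised as in step 21 to the C8 triethylsilyl ether of the dienyl epoxide F4, and Et3N·3HF then returns the route at 28.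

Step 21. Oxygen transfer may be slow or may meet the wrong alkene face, because the tartrate-bound titanium alkoxide needs the ring-trans alkene to turn its C5-side face outward; reclosure then competes and facial selectivity drops. The fallback sets out from 27 and replaces hydroxyl-directed delivery by a reagent-controlled, non-directed dioxirane: the D-fructose-derived ketone with KHSO5 in MeCN/dimethoxymethane/aqueous K2CO3 at −10 °C (Shi epoxidation). This reagent prefers ring-trans trisubstituted alkenes over cis ones, and its spiro transition-state model points to the same C1=C10 face as L-(+)-tartrate. It comes back to the route at 28 and makes no new compound (F0).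

Step 22. The two hydroxyls may compete as directing groups (the C14 alkoxide could send oxygen to C2=C3), and the Lewis-acidic vanadium could open the vinyl oxirane, so regiocontrol is lost. The fallback sets out from 28 and makes a substrate with one director only: silylation of the primary hydroxyl (Et3SiCl, imidazole, −40 °C) gives the C14 triethylsilyl ether of the dienyl epoxide F5. VO(acac)2/tBuOOH then has only the C8 hydroxyl to bind and should give 31 directly. The route is rejoined at 31, which is esterified and desilylated as in step 23.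

**Further compounds**
F1 | step 20 | C8,C14-bis(triethylsilyl) ether of 26 | CC[Si](CC)(CC)OC[C@@]12C=CC=C(C)[C@@H]1[C@H]3OC(=O)C(COC(C)=O)=C3[C@@H](O[Si](CC)(CC)CC)C2
F2 | step 20 | C8,C14-bis(triethylsilyl) ether of trienolide 27 | CC[Si](CC)(CC)O[C@H]1C/C(CO[Si](CC)(CC)CC)=C/C=C\C(C)=C/[C@H]2OC(=O)C(COC(C)=O)=C12
F3 | step 20 | C8 triethylsilyl ether of trienolide 27 | CC[Si](CC)(CC)O[C@H]1C/C(CO)=C/C=C\C(C)=C/[C@H]2OC(=O)C(COC(C)=O)=C12
F4 | step 20 | C8 triethylsilyl ether of dienyl epoxide 28 | CC[Si](CC)(CC)O[C@H]1C[C@@]2(CO)O[C@@H]2/C=C\C(C)=C/[C@H]2OC(=O)C(COC(C)=O)=C12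
F0 | step 21 | none | none
F5 | step 22 | C14 triethylsilyl ether of dienyl epoxide 28 | O[C@H]1C[C@@]2(CO[Si](CC)(CC)CC)O[C@@H]2/C=C\C(C)=C/[C@H]2OC(=O)C(COC(C)=O)=C12
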